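The malonate diester is cut at both ester C–O bonds into malonic acid and two molecules of (5S,9S,10S)-labda-7,13E-dien-15-ol. Ring B of the labdane is bought: (R)-carvone supplies C5–C10, the C8 methyl, the C7=C8 alkene and the C5 stereocenter, and its isopropenyl group is C4 with both methyls, one still as =CH2. Ring A (C1–C2–C3–C4–C5–C10) is closed last, in the key step: hydrogen-atom transfer to the isopropenyl group of a monocyclic carvone gives the tertiary C4 radical, which adds 6-endo to an acrylate arm on C10 and creates the quaternary C4. C10 and C9 are relayed from C5; the temporary ester is excised afterwards.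

Key step: step 3

Remark: labdane numbering (C1–C20) is used for the atoms of all intermediates; commercial (R)-(−)-carvone is the only source of absolute configuration.

Step 1
Reactants: 1 (R)-(−)-carvone
Product: 2 (5R)-2,6-dimethyl-5-(prop-1-en-2-yl)cyclohex-2-en-1-one (6-methylcarvone; both epimers at the new methyl-bearing carbon C10)
Conditions: LiN(iPr)2, THF, −78 °C; MeI, −78 → 0 °C
Reagents that add atoms: iodomethane CI
Why: Kinetic deprotonation at the α'-carbon (C10) gives the cross-conjugated lithium enolate, which is C-methylated (enolate alkylation), and the epimer mixture is harmless because C10 is re-enolized in step 2.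

Step 2
Reactants: 2 6-methylcarvone; 3 methyl 2-(bromomethyl)acrylate
Product: 4 methyl 2-{[(1S,6S)-1,3-dimethyl-2-oxo-6-(prop-1-en-2-yl)cyclohex-3-en-1-yl]methyl}prop-2-enoate (acrylate arm trans to isopropenyl; C10 methyl cis to it)
Conditions: LiN(iPr)2, THF/DMPU, −78 °C; 3, −78 → −20 °C
Reagents that add atoms: none
Why: Enolate alkylation with the allylic bromide (SN2 or SN2') should occur on the face of the tetrasubstituted C9–C10 enolate anti to the C5 isopropenyl group, which sets the quaternary C10 (10S) with the C1 arm trans to C4 and so fixes the later trans ring fusion.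

Step 3
Reactants: 4 acrylate-armed 6-methylcarvone
Product: 5 methyl (4aS,8aS)-4,4,7,8a-tetramethyl-8-oxo-1,2,3,4,4a,5,8,8a-octahydronaphthalene-2-carboxylate (both C2 epimers)
Conditions: Fe(acac)3 (cat.), PhSiH3, EtOH/ethylene glycol, 60 °C, high dilution
Reagents that add atoms: none
Why: An iron hydride formed from Fe(acac)3 and PhSiH3 transfers a hydrogen atom to the terminal CH2 of the isopropenyl group (Markovnikov), so that this carbon becomes the second C4 methyl and C4 becomes a tertiary radical; the radical adds to the unsubstituted terminus (C3) of the 2-substituted acrylate, and the resulting C2 α-ester radical is reduced and protonated. The closest known reaction type is the iron-mediated reductive olefin–acceptor coupling (Mukaiyama-type HAT-initiated Giese addition) in its intramolecular form. Ring A (C1–C2–C3–C4–C5–C10) is closed by the C3–C4 bond in a 6-endo-trig mode, while ring B is the carvone ring that was present from the start. C5 and C10 are not touched, the trans ring fusion follows from the trans arrangement of the two arms set in step 2, and the only new stereocenter, C2, is uncontrolled and is erased in step 5. The step needs hydrogen-atom transfer to the electron-rich 1,1-disubstituted alkene in preference to the acrylate and the enone, which the polarity of the metal hydride should secure. It also needs 6-endo over 5-exo closure, which the ester on C2 secures by blocking the internal alkene carbon and stabilising the adduct radical.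

Step 4
Reactants: 5 bicyclic keto ester
Product: 6 (4aS,8aS)-4,4,7,8a-tetramethyl-8-oxo-1,2,3,4,4a,5,8,8a-octahydronaphthalene-2-carboxylic acid (both C2 epimers)
Conditions: LiOH, THF/MeOH/H2O, rt; then aq. HCl
Reagents that add atoms: lithium hydroxide [Li+].[OH-]
Why: Saponification of the unhindered methyl ester, to which the hindered enone should be inert, and the C2 configuration does not matter.

Step 5
Reactants: 6 bicyclic keto acid
Product: 7 (4aS,8aS)-2,5,5,8a-tetramethyl-4a,5,6,7,8,8a-hexahydronaphthalen-1(4H)-one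
Conditions: 9-mesityl-10-phenylacridinium tetrafluoroborate (cat.), PhSSPh (cat.), i-Pr2NEt (cat.), CF3CH2OH, 450 nm LEDs, rt
Reagents that add atoms: none
Why: Photoredox hydrodecarboxylation, in which the carboxylate is oxidized by the excited acridinium, loses CO2 and the secondary C2 radical takes a hydrogen atom from thiophenol, removes the temporary activating group together with the C2 stereocenter.

Step 6
Reactants: 7 bicyclic enone; 8 (4-bromobut-1-yn-1-yl)trimethylsilane
Product: 11 (4aS,8aS)-1-(but-3-yn-1-yl)-2,5,5,8a-tetramethyl-1,4,4a,5,6,7,8,8a-octahydronaphthalen-1-ol, via Grignard reagent 9 (not isolated), via silylated carbinol 10 (not isolated)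
Conditions: 8, Mg, THF, rt; CeCl3, THF, −78 °C; 7, −78 → 0 °C; then K2CO3, MeOH, rt
Reagents that add atoms: none
Why: 1,2-Addition of the organocerium reagent derived from Grignard reagent 9 to the hindered C9 carbonyl (cerium suppresses enolization and conjugate addition), followed by base-mediated cleavage of the alkynyl C–Si bond; the carbinol configuration is of no consequence because C9 becomes trigonal in step 7.

Step 7
Reactants: 11 tertiary allylic alcohol
Product: 12 (4aS,8aS)-4-(but-3-yn-1-yl)-3,4a,8,8-tetramethyl-4a,5,6,7,8,8a-hexahydronaphthalen-2(1H)-one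
Conditions: pyridinium chlorochromate, 4 Å molecular sieves, CH2Cl2, rt
Reagents that add atoms: pyridinium chlorochromate [O-][Cr](=O)(=O)Cl.c1cc[nH+]cc1
Why: Babler–Dauben oxidative transposition, in which the tertiary allylic chromate ester undergoes a [3,3]-sigmatropic shift to C7 and is oxidized there, moves the carbonyl from C9 to C7 and leaves the side chain on C9 of a C8=C9 enone.

Step 8
Reactants: 12 transposed enone
Product: 13 (2S,4aS,8aS)-4-(but-3-yn-1-yl)-3,4a,8,8-tetramethyl-1,2,4a,5,6,7,8,8a-octahydronaphthalen-2-ol (7β-alcohol)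
Conditions: NaBH4, CeCl3·7H2O, MeOH, −78 → 0 °C
Reagents that add atoms: none
Why: Luche 1,2-reduction with axial hydride delivery to C7 from the α face of the rigid trans-fused bicycle should give the equatorial 7β-alcohol, the center from which C9 is relayed in step 9.

Step 9
Reactants: 13 allylic alcohol
Product: 16 (1S,4aS,8aS)-1-(but-3-yn-1-yl)-2,5,5,8a-tetramethyl-1,4,4a,5,6,7,8,8a-octahydronaphthalene, via sulfonylhydrazide 14 (not isolated), via allylic diazene 15 (not isolated)
Conditions: 2-nitrobenzenesulfonohydrazide, PPh3, diethyl azodicarboxylate, THF, −30 °C; then 23 °C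
Reagents that add atoms: none
Why: Mitsunobu displacement by the sulfonylhydrazide inverts C7, loss of sulfinic acid gives the 7α-diazene, and its retro-ene loss of N2 delivers hydrogen suprafacially to the α face of C9 while the alkene moves to C7=C8 (reductive 1,3-transposition of an allylic alcohol), which sets 9S.

Step 10
Reactants: 16 terminal alkyne
Product: 18 (5S,9S,10S)-labda-7,13E-dien-15-ol, via alkenylalane 17 (not isolated)
Conditions: AlMe3, Cp2ZrCl2 (cat.), CH2Cl2, 0 °C → rt; n-BuLi, THF, −78 °C; (CH2O)n, −78 °C → rt; aq. work-up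
Reagents that add atoms: trimethylaluminium C[Al](C)C; formaldehyde (from paraformaldehyde) C=O
Why: Negishi zirconium-catalysed carboalumination adds methyl and aluminium syn across the terminal alkyne (methyl to C13, aluminium to C14), and the derived alanate is hydroxymethylated with retention, which gives the 13E allylic alcohol.

Step 11
Reactants: 18 (5S,9S,10S)-labda-7,13E-dien-15-ol (2 equiv); 19 malonic acid
Product: 20 bis[(5S,9S,10S)-labda-7,13E-dien-15-yl] malonate
Conditions: N,N'-dicyclohexylcarbodiimide, 4-(dimethylamino)pyridine (cat.), CH2Cl2, 0 °C → rt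
Reagents that add atoms: none
Why: Steglich esterification of both carboxyl groups of malonic acid with two molecules of 18 under neutral conditions should leave the stereocenters and the trisubstituted alkenes untouched.

Compound list
1 | (R)-(−)-carvone, (5R)-2-methyl-5-(prop-1-en-2-yl)cyclohex-2-en-1-one | CC1=CC[C@@H](C(C)=C)CC1=O | starting material
2 | (5R)-2,6-dimethyl-5-(prop-1-en-2-yl)cyclohex-2-en-1-one (6-methylcarvone, both C6 epimers) | CC1=CC[C@@H](C(C)=C)C(C)C1=O | intermediate
3 | methyl 2-(bromomethyl)acrylate | C=C(CBr)C(=O)OC | starting material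
4 | methyl 2-{[(1S,6S)-1,3-dimethyl-2-oxo-6-(prop-1-en-2-yl)cyclohex-3-en-1-yl]methyl}prop-2-enoate | CC1=CC[C@@H](C(C)=C)[C@](C)(CC(=C)C(=O)OC)C1=O | intermediate
5 | methyl (4aS,8aS)-4,4,7,8a-tetramethyl-8-oxo-1,2,3,4,4a,5,8,8a-octahydronaphthalene-2-carboxylate (C2 epimers) | CC1=CC[C@H]2C(C)(C)CC(C(=O)OC)C[C@]2(C)C1=O | intermediate
6 | (4aS,8aS)-4,4,7,8a-tetramethyl-8-oxo-1,2,3,4,4a,5,8,8a-octahydronaphthalene-2-carboxylic acid (C2 epimers) | CC1=CC[C@H]2C(C)(C)CC(C(=O)O)C[C@]2(C)C1=O | intermediate
7 | (4aS,8aS)-2,5,5,8a-tetramethyl-4a,5,6,7,8,8a-hexahydronaphthalen-1(4H)-one | CC1=CC[C@H]2C(C)(C)CCC[C@]2(C)C1=O | intermediate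
8 | (4-bromobut-1-yn-1-yl)trimethylsilane | C[Si](C)(C)C#CCCBr | starting material
9 | [4-(trimethylsilyl)but-3-yn-1-yl]magnesium bromide | C[Si](C)(C)C#CCC[Mg]Br | intermediate
10 | (4aS,8aS)-2,5,5,8a-tetramethyl-1-[4-(trimethylsilyl)but-3-yn-1-yl]-1,4,4a,5,6,7,8,8a-octahydronaphthalen-1-ol (carbinol configuration not specified) | CC1=CC[C@H]2C(C)(C)CCC[C@]2(C)C1(O)CCC#C[Si](C)(C)C | intermediate
11 | (4aS,8aS)-1-(but-3-yn-1-yl)-2,5,5,8a-tetramethyl-1,4,4a,5,6,7,8,8a-octahydronaphthalen-1-ol (carbinol configuration not specified) | CC1=CC[C@H]2C(C)(C)CCC[C@]2(C)C1(O)CCC#C | intermediate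
12 | (4aS,8aS)-4-(but-3-yn-1-yl)-3,4a,8,8-tetramethyl-4a,5,6,7,8,8a-hexahydronaphthalen-2(1H)-one | CC1=C(CCC#C)[C@@]2(C)CCCC(C)(C)[C@@H]2CC1=O | intermediate
13 | (2S,4aS,8aS)-4-(but-3-yn-1-yl)-3,4a,8,8-tetramethyl-1,2,4a,5,6,7,8,8a-octahydronaphthalen-2-ol | CC1=C(CCC#C)[C@@]2(C)CCCC(C)(C)[C@@H]2C[C@@H]1O | intermediate
14 | N-[(2R,4aS,8aS)-4-(but-3-yn-1-yl)-3,4a,8,8-tetramethyl-1,2,4a,5,6,7,8,8a-octahydronaphthalen-2-yl]-2-nitrobenzenesulfonohydrazide | CC1=C(CCC#C)[C@@]2(C)CCCC(C)(C)[C@@H]2C[C@H]1N(N)S(=O)(=O)c1ccccc1[N+](=O)[O-] | intermediate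
15 | [(2R,4aS,8aS)-4-(but-3-yn-1-yl)-3,4a,8,8-tetramethyl-1,2,4a,5,6,7,8,8a-octahydronaphthalen-2-yl]diazene | CC1=C(CCC#C)[C@@]2(C)CCCC(C)(C)[C@@H]2C[C@H]1N=N | intermediate
16 | (1S,4aS,8aS)-1-(but-3-yn-1-yl)-2,5,5,8a-tetramethyl-1,4,4a,5,6,7,8,8a-octahydronaphthalene | CC1=CC[C@H]2C(C)(C)CCC[C@]2(C)[C@H]1CCC#C | intermediate
17 | dimethyl{(1E)-2-methyl-4-[(1S,4aS,8aS)-2,5,5,8a-tetramethyl-1,4,4a,5,6,7,8,8a-octahydronaphthalen-1-yl]but-1-en-1-yl}alane | C[Al](C)/C=C(\C)CC[C@H]1C(C)=CC[C@H]2C(C)(C)CCC[C@]12C | intermediate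
18 | (5S,9S,10S)-labda-7,13E-dien-15-ol, (2E)-3-methyl-5-[(1S,4aS,8aS)-2,5,5,8a-tetramethyl-1,4,4a,5,6,7,8,8a-octahydronaphthalen-1-yl]pent-2-en-1-ol | OC/C=C(\C)CC[C@H]1C(C)=CC[C@H]2C(C)(C)CCC[C@]12C | intermediate
19 | malonic acid | OC(=O)CC(=O)O | starting material
20 | bis[(5S,9S,10S)-labda-7,13E-dien-15-yl] malonate | CC1=CC[C@H]2C(C)(C)CCC[C@]2(C)[C@H]1CC/C(C)=C/COC(=O)CC(=O)OC/C=C(\C)CC[C@H]1C(C)=CC[C@H]2C(C)(C)CCC[C@]12C | target

Total step count: 11 steps. Longest linear sequence: 11 steps (1 → 20).

Steps most likely to fail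

Step 3. Hydrogen-atom transfer may outrun ring closure, so that the tertiary radical is simply reduced to the isopropyl compound, or the radical may add to the enone of a second molecule. The fallback replaces the radical closure by a cationic one, sets out from 2 and returns at 7. Commercial 3-(trimethylsilyl)prop-2-yn-1-ol would be semihydrogenated (H2, Ni(OAc)2·4H2O/NaBH4, ethylenediamine, EtOH) to (Z)-3-(trimethylsilyl)prop-2-en-1-ol F1 and converted with CBr4/PPh3 into (Z)-(3-bromoprop-1-en-1-yl)trimethylsilane F2. The lithium enolate of 2 would be alkylated with it, again anti to the isopropenyl group, to give the vinylsilane-armed carvone F3. Protonation of the isopropenyl group (CF3CO2H, CH2Cl2, 0 °C) would generate the C4 cation, and vinylsilane-terminated cation–olefin cyclization with ipso attack of C3 and loss of silicon would give the ring A diene-one F4. Hydrogenation of its disubstituted C2=C3 alkene with RhCl(PPh3)3 and H2 would give 7.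

Step 6. Enolization by γ-deprotonation, or reduction of the very hindered C9 carbonyl, may compete with addition of the primary organometallic. The fallback builds the C9–C11 bond by olefination and sets out from 7, returning at 16. Wittig methylenation (Ph3PCH3Br, KOt-Bu, toluene, 90 °C) would give drima-7,9(11)-diene F5. Hydroboration of the exocyclic alkene from the α face (9-borabicyclo[3.3.1]nonane, THF; then NaOH, H2O2) would give drim-7-en-11-ol F6 with 9α-H. Iodination (I2, PPh3, imidazole) would give 11-iododrim-7-ene F7, and alkylation of lithiated 1-(trimethylsilyl)propyne (n-BuLi, THF/DMPU) with it would give the silylated alkyne F8. K2CO3 in MeOH would then give 16. This path also bypasses steps 7 to 9.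

Step 9. The Mitsunobu displacement at the allylic C7 next to a tetrasubstituted alkene may give way to elimination to a diene or to SN2' attack, with loss of the stereochemical relay. The fallback uses organopalladium chemistry, sets out from 13 and returns at 16. Acylation (ClCO2Me, pyridine, CH2Cl2) would give the allylic methyl carbonate F9. Formate reduction with zerovalent palladium (Pd2(dba)3, PBu3, HCO2H, Et3N, THF, rt) would ionize it with inversion and deliver hydride from the metal-bearing α face to the more substituted terminus C9, giving 16.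

Further compounds
F1 | step 3 | (Z)-3-(trimethylsilyl)prop-2-en-1-ol | OC/C=C\[Si](C)(C)C
F2 | step 3 | (Z)-(3-bromoprop-1-en-1-yl)trimethylsilane | BrC/C=C\[Si](C)(C)C
F3 | step 3 | (5S,6S)-2,6-dimethyl-5-(prop-1-en-2-yl)-6-[(2Z)-3-(trimethylsilyl)prop-2-en-1-yl]cyclohex-2-en-1-one | CC1=CC[C@@H](C(C)=C)[C@](C)(C/C=C\[Si](C)(C)C)C1=O
F4 | step 3 | (4aS,8aS)-2,5,5,8a-tetramethyl-4a,5,8,8a-tetrahydronaphthalen-1(4H)-one | CC1=CC[C@H]2C(C)(C)C=CC[C@]2(C)C1=O
F5 | step 6 | drima-7,9(11)-diene | C=C1C(C)=CC[C@H]2C(C)(C)CCC[C@]12C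
F6 | step 6 | drim-7-en-11-ol | OC[C@H]1C(C)=CC[C@H]2C(C)(C)CCC[C@]12C
F7 | step 6 | 11-iododrim-7-ene | IC[C@H]1C(C)=CC[C@H]2C(C)(C)CCC[C@]12C
F8 | step 6 | trimethyl{4-[(1S,4aS,8aS)-2,5,5,8a-tetramethyl-1,4,4a,5,6,7,8,8a-octahydronaphthalen-1-yl]but-1-yn-1-yl}silane | C[Si](C)(C)C#CCC[C@H]1C(C)=CC[C@H]2C(C)(C)CCC[C@]12C
F9 | step 9 | (2S,4aS,8aS)-4-(but-3-yn-1-yl)-3,4a,8,8-tetramethyl-1,2,4a,5,6,7,8,8a-octahydronaphthalen-2-yl methyl carbonate | CC1=C(CCC#C)[C@@]2(C)CCCC(C)(C)[C@@H]2C[C@@H]1OC(=O)OC
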